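## The problem

The target, 5-hydroxy-3,7-dimethoxy-4'-(3-methylbut-2-enyloxy)flavone 12 (C22H22O6), is a 2-aryl-4H-chromen-4-one in which ring A, a phloroglucinol with oxygens at C5, C7 and C8a, is fused to the pyranone ring C along C4a–C8a and ring B sits on C2. It has no stereocentre, so nothing in the molecule has to control anything else; the only stereochemical matter is the double-bond geometry of open-chain intermediates. The real task is to tell four oxygens apart: methyl ethers at C3 and C7, a free hydroxyl at C5 and a prenyl ether at C4'. The prenyl ether is the fragile group: it ionises to an allyl cation under Brønsted or Lewis acid and rearranges on strong heating, so it cannot be present during an acid-mediated ring closure or a Lewis-acid dealkylation. C3 is best brought in already oxygenated, which rules out a direct phenol plus β-keto ester condensation with its coumarin-versus-chromone ambiguity. The feature that opens the route is ring A itself: with O5 and O7 both methylated, the two carbons ortho to O1 (the future C4a and C8) are equivalent, and each is ortho to O1, ortho to one OMe and para to the other, so a C4 acylium ion tethered through O1–C2–C3 can close ring C at carbon without a regiochemical question. Afterwards the 5-OMe differs from the 3- and 7-OMe by its peri relationship to the C4 carbonyl, which allows it alone to be removed.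

## Retrosynthesis

**O4'–prenyl bond.** Cutting the allylic C–O bond of 12 gives 5,4'-dihydroxy-3,7-dimethoxyflavone 10 and prenyl bromide 11. This cut comes first because the prenyl ether would survive neither the ring closure nor the demethylation. The forward step must alkylate one of two phenols; the 5-OH is hydrogen-bonded to the C4 carbonyl and far less nucleophilic than the 4'-OH.

**O5–CH3 and O4'–CH(CH3)2 bonds.** Diol 10 is traced to 4'-isopropoxy-3,5,7-trimethoxyflavone 9. Both cleavages are asked of one reagent, BCl3, which removes a methyl group peri to a carbonyl through a six-membered chelate and cleaves secondary alkyl aryl ethers. The isopropyl group is chosen over benzyl because it should survive strong protic acid. Keeping O5 as a methyl ether until this point preserves the symmetry of ring A for the ring closure.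

**C4–C4a bond (key step).** Opening ring C of 9 at the acyl–aryl bond gives (E)-3-(3,5-dimethoxyphenoxy)-3-(4-isopropoxyphenyl)-2-methoxyacrylic acid 8. Against the more usual closure at O1–C2 from an o-hydroxyaryl diketone, this cut needs no ortho-hydroxy ketone on ring A and no selective mono-protection of a phloroglucinol. Ring A enters as a symmetric phenol, and the precursor is an open-chain acid with one ring fewer. The forward reaction must turn the acid into an acylating species and deliver it to the carbon ortho to the aryl ether oxygen.

**O1–C2 bond.** Acid 8 comes from its methyl ester 7. The aryl enol ether bond of 7 is cut to 3,5-dimethoxyphenol 6 and the enol tosylate 5, methyl (E)-3-(4-isopropoxyphenyl)-2-methoxy-3-(tosyloxy)acrylate. Forming this bond before the ring closure fixes the oxygen on the future C2. The forward addition–elimination must take place at a β-carbon that is only moderately electrophilic, and it should keep the aryloxy group cis to the ester.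

**C2–C3 bond.** Tosylate 5 derives from β-keto ester 4, methyl 3-(4-isopropoxyphenyl)-2-methoxy-3-oxopropanoate. The bond between the ketone carbon and the methoxy-bearing carbon is cut to 4-isopropoxybenzoyl chloride 3, made in the flask from 4-isopropoxybenzoic acid 1, and the lithium enolate of methyl methoxyacetate 2. The acid chloride is preferred to an alkoxybenzoate ester because the α-alkoxy ester enolate would otherwise condense with itself faster than with a deactivated aryl ester.

## Roads not taken

Alternative 1: C4 delivered by carbon monoxide in a carbonylative α-arylation. The cut removes the C4–C4a and C3–C4 bonds together. In the forward sense 2-iodo-1,3,5-trimethoxybenzene A2, carbon monoxide and the enolate of 1-(4-isopropoxyphenyl)-2-methoxyethan-1-one A3 would combine under Pd(dba)2 and Xantphos to give the 1,3-diketone A1.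
- Merits: it is convergent, makes two C–C bonds in one operation and has no alkene geometry to manage. In convergence it is better than the chosen plan.
- Weak points: no ring closes. Iodide A2 is electron-rich and flanked by two methoxy groups, so the acylpalladium intermediate is hindered. It must be intercepted by the hindered α-alkoxy enolate of ketone A3 while direct α-arylation without CO competes. A1 carries three methoxy groups on ring A, so one ortho oxygen must be unmasked to close ring C and a second demethylation is needed later for the 5-OH.
- Comparison: the step count to 9 is about the same. The chosen plan sets against the convergence a ring-forming key step without gas or transition metal, and a single demethylation event.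

Alternative 2: ring C closed at C2–C3 by an intramolecular Wittig olefination. The cut is the C2=C3 double bond. The α-methoxy acylphosphorane A5, which carries two 4-(prenyloxy)benzoate esters on ring A, would olefinate one of these ester carbonyls on heating in toluene and give flavone A4. Saponification of the remaining ester of A4 leads to 12.
- Merits: the prenyl ether is carried from the start under neutral conditions, the two ester groups make the closure free of regiochemistry, and the end game needs neither a Lewis acid nor a selective alkylation. In end-game economy this road is better.
- Weak points: A5 is an α-alkoxy-substituted stabilised ylide that is hard to make. Its phosphonium precursor would have to come from an α-halo ether, or from acylation of a methoxymethylene ylide in the presence of two aryl esters that the ylide can also attack. One equivalent of the ring B acyl unit and one of the phosphine oxide by-product are discarded.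
- Comparison: the chosen plan needs two steps after ring closure instead of one, but each intermediate before the key step is made by a standard reaction.

Alternative 3: a symmetric difluoro ring A with ring C closed by SNAr. The cut is the C8a–O1 bond. The enolate of diketone A7 (K2CO3, DMF) would displace one of its two ortho fluorides through oxygen and give the 5-fluoroflavone A6.
- Merits: all steps are basic, so the prenyl ether can be present throughout, and the two fluorines remove the regiochemical question just as the two methoxy groups do in the chosen plan. In mildness this road is better than a closure in strong acid.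
- Weak points: the 5-fluoride of A6 must afterwards be exchanged for hydroxyl with an oxygen nucleophile, which competes with addition at C2 and opening of the pyranone. The 2,6-difluoro-4-methoxybenzoyl building block is more costly than a phenol, and the α-methoxy diketone A7 still has to be assembled.
- Comparison: the chosen plan uses 3,5-dimethoxyphenol and a chelation-directed demethylation in place of a C–F to C–O exchange. It pays for this with a late protecting-group exchange at O4'.

Key step: step 5

## Route

Remark: enol derivatives 5, 7 and 8 are drawn as the isomer with the oxygen substituent on the β-carbon cis to the carboxyl carbon, the isomer expected from chelation-controlled tosylation and retentive addition–elimination.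

Step 1
Reactants: 1 4-isopropoxybenzoic acid; 2 methyl methoxyacetate
Product: 4 methyl 3-(4-isopropoxyphenyl)-2-methoxy-3-oxopropanoate (racemic), via 4-isopropoxybenzoyl chloride 3 (not isolated)
Conditions: (COCl)2, cat. DMF, CH2Cl2, 0 °C to rt, evaporate; crude 3 added to 2 (2.1 equiv) pre-treated with LiN(SiMe3)2 (2.2 equiv), THF, −78 °C; aq. NH4Cl
Reagents that add atoms: none
Why: Acid chloride formation followed by C-acylation of a lithium ester enolate (crossed Claisen-type acylation); the second equivalent of enolate deprotonates the more acidic β-keto ester as it forms and so shields it from a second acylation, and the aryl isopropyl ether is inert to both stages.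

Step 2
Reactants: 4 methyl 3-(4-isopropoxyphenyl)-2-methoxy-3-oxopropanoate
Product: 5 methyl (E)-3-(4-isopropoxyphenyl)-2-methoxy-3-(tosyloxy)acrylate (tosyloxy cis to the ester)
Conditions: TsCl, TMEDA, LiCl, EtOAc, 0 °C to rt
Reagents that add atoms: p-toluenesulfonyl chloride, Cc1ccc(S(=O)(=O)Cl)cc1
Why: O-Sulfonylation of a β-keto ester enolate (stereodefined enol tosylate formation); lithium chelation between the ketone and ester oxygens holds the enolate in a U shape, so the tosyloxy group should end up cis to the ester, which is the (E) isomer here because the 2-methoxy group outranks the ester carbon.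

Step 3
Reactants: 5 methyl (E)-3-(4-isopropoxyphenyl)-2-methoxy-3-(tosyloxy)acrylate; 6 3,5-dimethoxyphenol
Product: 7 methyl (E)-3-(3,5-dimethoxyphenoxy)-3-(4-isopropoxyphenyl)-2-methoxyacrylate (aryloxy cis to the ester)
Conditions: Cs2CO3, DMF, 60 °C
Reagents that add atoms: none
Why: Nucleophilic vinylic substitution by addition–elimination, the bond formation known from phenoxides and β-chloro- or β-sulfonyloxy-acrylates; the phenoxide adds to the β-carbon, the ester enolate expels tosylate, and retention is expected because tosylate should leave faster than the enolate rotates.

Step 4
Reactants: 7 methyl (E)-3-(3,5-dimethoxyphenoxy)-3-(4-isopropoxyphenyl)-2-methoxyacrylate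
Product: 8 (E)-3-(3,5-dimethoxyphenoxy)-3-(4-isopropoxyphenyl)-2-methoxyacrylic acid
Conditions: LiOH, THF/MeOH/H2O, 40 °C; then 1 M HCl to pH 3 at 0 °C
Reagents that add atoms: lithium hydroxide, [Li+].[OH-]
Why: Ester saponification; hydroxide should attack the ester carbonyl faster than the donor-substituted β-carbon, the carboxylate then deactivates the alkene, and cold, brief acidification avoids hydrolysis of the aryl enol ether.

Step 5
Reactants: 8 (E)-3-(3,5-dimethoxyphenoxy)-3-(4-isopropoxyphenyl)-2-methoxyacrylic acid
Product: 9 4'-isopropoxy-3,5,7-trimethoxyflavone
Conditions: P2O5–MeSO3H (Eaton's reagent), rt to 40 °C; poured onto ice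
Reagents that add atoms: none
Why: Intramolecular Friedel–Crafts acylation: the acid becomes a mixed anhydride and then a conjugated acylium ion, which attacks the ring A carbon ortho to the aryl ether oxygen, and loss of a proton restores aromaticity to form the C4–C4a bond. The closest known reaction is the acid-mediated cyclisation of β-aryloxycinnamic and aryloxyfumaric acids to flavones and chromones. Ring C closes as a six-membered ring by exo attack of the arene on the acyl carbon. No stereocentre is formed. Regioselectivity on ring A is not an issue because the two ortho carbons are equivalent, and the carbon between the two methoxy groups cannot reach the tether. The attacked carbon is activated by O1 (ortho), one OMe (ortho) and the other OMe (para), whereas the competing ring B carbon is meta to its alkoxy group and would give a five-membered indenone, so ring A should win by a wide margin. The (E) geometry places the acyl group next to ring A; any (Z) acid is expected to equilibrate by reversible protonation at the methoxy-bearing carbon of the push–pull alkene. The 4'-O-isopropyl group, conjugated to the protonated chromone, should resist cleavage at this temperature.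

Step 6
Reactants: 9 4'-isopropoxy-3,5,7-trimethoxyflavone
Product: 10 5,4'-dihydroxy-3,7-dimethoxyflavone
Conditions: BCl3 (excess), CH2Cl2, −78 to 0 °C; then H2O
Reagents that add atoms: none
Why: Lewis-acid ether cleavage; BCl3 bound to the C4 carbonyl removes the peri 5-O-methyl group through a six-membered boron chelate and also cleaves the secondary isopropyl ether, while the 7-OMe (no chelate) and the 3-OMe (only a strained five-membered chelate possible) should remain.

Step 7
Reactants: 10 5,4'-dihydroxy-3,7-dimethoxyflavone; 11 prenyl bromide (1-bromo-3-methylbut-2-ene)
Product: 12 5-hydroxy-3,7-dimethoxy-4'-(3-methylbut-2-enyloxy)flavone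
Conditions: K2CO3 (1.2 equiv), 11 (1.1 equiv), acetone, 50 °C
Reagents that add atoms: none
Why: Williamson ether synthesis; the 4'-OH is the only free acidic phenol, whereas the 5-OH is held in a hydrogen bond to the C4 carbonyl and should not be alkylated by one equivalent of the allylic bromide under carbonate conditions.

## Compound list

1 | 4-isopropoxybenzoic acid | CC(C)Oc1ccc(C(=O)O)cc1 | starting material
2 | methyl methoxyacetate | COCC(=O)OC | starting material
3 | 4-isopropoxybenzoyl chloride | CC(C)Oc1ccc(C(Cl)=O)cc1 | intermediate
4 | methyl 3-(4-isopropoxyphenyl)-2-methoxy-3-oxopropanoate (racemic, enolisable centre) | COC(C(=O)OC)C(=O)c1ccc(OC(C)C)cc1 | intermediate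
5 | methyl (E)-3-(4-isopropoxyphenyl)-2-methoxy-3-(tosyloxy)acrylate | CO/C(C(=O)OC)=C(/OS(=O)(=O)c1ccc(C)cc1)c1ccc(OC(C)C)cc1 | intermediate
6 | 3,5-dimethoxyphenol | COc1cc(O)cc(OC)c1 | starting material
7 | methyl (E)-3-(3,5-dimethoxyphenoxy)-3-(4-isopropoxyphenyl)-2-methoxyacrylate | CO/C(C(=O)OC)=C(/Oc1cc(OC)cc(OC)c1)c1ccc(OC(C)C)cc1 | intermediate
8 | (E)-3-(3,5-dimethoxyphenoxy)-3-(4-isopropoxyphenyl)-2-methoxyacrylic acid | CO/C(C(=O)O)=C(/Oc1cc(OC)cc(OC)c1)c1ccc(OC(C)C)cc1 | intermediate
9 | 4'-isopropoxy-3,5,7-trimethoxyflavone | COc1cc(OC)c2c(=O)c(OC)c(-c3ccc(OC(C)C)cc3)oc2c1 | intermediate
10 | 5,4'-dihydroxy-3,7-dimethoxyflavone | COc1cc(O)c2c(=O)c(OC)c(-c3ccc(O)cc3)oc2c1 | intermediate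
11 | prenyl bromide (1-bromo-3-methylbut-2-ene) | CC(C)=CCBr | starting material
12 | 5-hydroxy-3,7-dimethoxy-4'-(3-methylbut-2-enyloxy)flavone | COc1cc(O)c2c(=O)c(OC)c(-c3ccc(OCC=C(C)C)cc3)oc2c1 | target

## Step count and risks

Total: 7 steps. Longest linear sequence: 7 steps (from 1 to 12).

**Step 5 (key step).**
- What may go wrong: cyclisation onto ring B from any acid whose acyl group lies next to ring B, if geometric equilibration is slower than acylation; protonation of the push–pull alkene followed by decarboxylation before the acid is activated; acid-induced loss of the isopropyl group.
- Fallback: close ring C at O1–C2 instead. Setting out from 6, BF3·OEt2-mediated ortho-acylation with methoxyacetic acid (Fries-type, directed by the phenol oxygen) should give 1-(2-hydroxy-4,6-dimethoxyphenyl)-2-methoxyethan-1-one F1. C-Aroylation of its lithium dianion with 3 (made from 1 as in step 1; LiN(SiMe3)2, THF, −78 °C to rt) reaches the diketone of a Baker–Venkataraman sequence in one flask and should give 1-(2-hydroxy-4,6-dimethoxyphenyl)-3-(4-isopropoxyphenyl)-2-methoxypropane-1,3-dione F2. Cyclodehydration (TsOH, toluene, reflux) returns to the route at 9.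

**Step 3.**
- What may go wrong: attack of the phenoxide on the sulfonyl sulfur instead of the β-carbon, which hands the tosyl group to the phenol and regenerates the enolate of 4; slow addition, because the β-carbon belongs to an enol ether as well as to an acrylate; loss of geometry through a long-lived ester enolate. A tosylation in step 2 that gives the wrong geometry, or chlorinates at carbon, would show up here as well.
- Fallback: set out from 4 and bypass 5. Chelation-controlled triflation (Tf2O, aq. LiOH, toluene, 0 °C) should give methyl (E)-3-(4-isopropoxyphenyl)-2-methoxy-3-(trifluoromethylsulfonyloxy)acrylate F3. Its C–O coupling with 6 (Pd2(dba)3, 2-(di-tert-butylphosphino)biphenyl, K3PO4, toluene, 100 °C) runs through oxidative addition at zerovalent palladium and not through conjugate addition, and returns to the route at 7.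

**Step 1.**
- What may go wrong: O-acylation or double acylation of the enolate, and self-condensation of the α-alkoxy ester enolate if the mixture warms before the acid chloride is consumed.
- Fallback: set out from 2 and separate C–C bond formation from the oxidation level. Aldol addition of the same lithium enolate to 4-isopropoxybenzaldehyde F4, a purchased aldehyde, should give methyl 3-hydroxy-3-(4-isopropoxyphenyl)-2-methoxypropanoate F5, as a diastereomer mixture of no consequence. Dess–Martin oxidation returns to the route at 4.

**Step 4.**
- What may go wrong: hydroxide adding at the β-carbon and expelling the phenoxide (the reverse of step 3), or hydrolysis of the aryl enol ether and decarboxylation during acidification.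
- Fallback: set out from 7 and cleave the ester at the alkyl–oxygen bond with LiI in refluxing ethyl acetate (substitution at the ester methyl group, no hydroxide), returning to the route at 8 after mild acidification. No new compound is made on this path; its entry is F0.

## Further compounds

F1 | step 5 | 1-(2-hydroxy-4,6-dimethoxyphenyl)-2-methoxyethan-1-one | COCC(=O)c1c(O)cc(OC)cc1OC
F2 | step 5 | 1-(2-hydroxy-4,6-dimethoxyphenyl)-3-(4-isopropoxyphenyl)-2-methoxypropane-1,3-dione (racemic, enolisable centre) | COc1cc(O)c(C(=O)C(OC)C(=O)c2ccc(OC(C)C)cc2)c(OC)c1
F3 | step 3 | methyl (E)-3-(4-isopropoxyphenyl)-2-methoxy-3-(trifluoromethylsulfonyloxy)acrylate | CO/C(C(=O)OC)=C(/OS(=O)(=O)C(F)(F)F)c1ccc(OC(C)C)cc1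
F4 | step 1 | 4-isopropoxybenzaldehyde | CC(C)Oc1ccc(C=O)cc1
F5 | step 1 | methyl 3-hydroxy-3-(4-isopropoxyphenyl)-2-methoxypropanoate (diastereomer mixture, racemic) | COC(C(=O)OC)C(O)c1ccc(OC(C)C)cc1
F0 | step 4 | none | none
A1 | alternative 1 | 1-(4-isopropoxyphenyl)-2-methoxy-3-(2,4,6-trimethoxyphenyl)propane-1,3-dione (enolisable centre) | COc1cc(OC)c(C(=O)C(OC)C(=O)c2ccc(OC(C)C)cc2)c(OC)c1
A2 | alternative 1 | 2-iodo-1,3,5-trimethoxybenzene | COc1cc(OC)c(I)c(OC)c1
A3 | alternative 1 | 1-(4-isopropoxyphenyl)-2-methoxyethan-1-one | COCC(=O)c1ccc(OC(C)C)cc1
A4 | alternative 2 | 3,7-dimethoxy-4'-(prenyloxy)flavon-5-yl 4-(prenyloxy)benzoate | COc1cc(OC(=O)c2ccc(OCC=C(C)C)cc2)c2c(=O)c(OC)c(-c3ccc(OCC=C(C)C)cc3)oc2c1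
A5 | alternative 2 | 5-methoxy-2-[2-methoxy-2-(triphenylphosphoranylidene)acetyl]-1,3-phenylene bis[4-(prenyloxy)benzoate] | COc1cc(OC(=O)c2ccc(OCC=C(C)C)cc2)c(C(=O)C(OC)=P(c2ccccc2)(c2ccccc2)c2ccccc2)c(OC(=O)c2ccc(OCC=C(C)C)cc2)c1
A6 | alternative 3 | 5-fluoro-3,7-dimethoxy-4'-(prenyloxy)flavone | COc1cc(F)c2c(=O)c(OC)c(-c3ccc(OCC=C(C)C)cc3)oc2c1
A7 | alternative 3 | 1-(2,6-difluoro-4-methoxyphenyl)-2-methoxy-3-[4-(prenyloxy)phenyl]propane-1,3-dione (enolisable centre) | COc1cc(F)c(C(=O)C(OC)C(=O)c2ccc(OCC=C(C)C)cc2)c(F)c1
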